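**Retrosynthetic overview**
1. The last C–C bond made is the one between the vinylic CH of the (6E)-C(CH3)=CH olefin and the neighbouring CH2 of the CH2–CH2 tether. It comes from 9-BBN hydroboration of the dienyl butenolide 20 (C11) and B-alkyl Suzuki–Miyaura coupling with the (E)-alkenyl iodide 5 (C14); desilylation then gives the target.
2. Enabling feature: the two trisubstituted olefins are 1,5-related through CH2–CH2, so the right half can carry this unit as a terminal vinyl group conjugated to the C(CH2OR)=CH olefin. Its CH2= terminus is the only alkene 9-BBN should touch (the trisubstituted olefin, the butenolide ring C=C and the lactone C=O are inert), and the tetrasubstituted cyclohexene ring olefin of 5 is a spectator.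
3. 20 comes from Stille vinylation of (Z)-alkenyl iodide 19, which comes from closure of the butenolide ring on α-hydroxy ketone 17 (Ph3P=C=C=O, O-acylation then intramolecular Wittig). 17 comes from RAMP-hydrazone alkylation of 2,2-dimethyl-1,3-dioxan-5-one with (Z)-allylic bromide 10 (sets the only stereocentre); 10 comes from but-2-yne-1,4-diol by trans-hydroalumination/iodination, which fixes the second olefin geometry.
4. 5 comes from terminal alkyne 3 by zirconium-catalysed syn-carboalumination/iodination (fixes 6E); 3 comes from dihydro-β-ionone.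
5. Rings: the cyclohexene ring is bought with dihydro-β-ionone; the temporary 1,3-dioxane ring (bought) is opened in step 9; the butenolide ring is the only ring formed (step 11), before the fragment union.

Key step: step 13

Remark (assumption): the facial sense of the hydrazone alkylation is taken from the SAMP series, which leads to (S)-4-alkyl-2,2-dimethyl-1,3-dioxan-5-ones, so the enantiomeric auxiliary RAMP is used for the (R) centre; the C=N geometry of hydrazone 14 is left open because it is lost in step 8.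

**Step 1**
Reactants: 1 dihydro-β-ionone, 4-(2,6,6-trimethylcyclohex-1-en-1-yl)butan-2-one
Product: 3 2-(but-3-yn-1-yl)-1,3,3-trimethylcyclohex-1-ene, via enol phosphate 2 (not isolated)
Conditions: LiN(i-Pr)2 (1.05 equiv), THF, −78 °C; ClP(O)(OEt)2, −78 °C → rt; then LiN(i-Pr)2 (2.3 equiv), −78 °C → rt; H2O
Reagents that add atoms: none
Why: Kinetic deprotonation at the methyl group, O-phosphorylation and base-induced elimination of the terminal enol phosphate (methyl ketone to terminal alkyne via the enol phosphate) should deliver the alkyne, the tetrasubstituted ring olefin being inert.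

**Step 2**
Reactants: 3 2-(but-3-yn-1-yl)-1,3,3-trimethylcyclohex-1-ene
Product: 5 2-[(3E)-4-iodo-3-methylbut-3-en-1-yl]-1,3,3-trimethylcyclohex-1-ene, via alkenylalane 4 (not isolated)
Conditions: Me3Al (2.0 equiv), Cp2ZrCl2 (0.25 equiv), CH2Cl2, 0 °C → rt; then I2, THF, −30 → 0 °C
Reagents that add atoms: trimethylaluminium, C[Al](C)C; iodine, II
Why: Zirconium-catalysed syn-methylalumination of the terminal alkyne (Negishi carboalumination) puts methyl on the internal and aluminium on the terminal carbon, and iodinolysis with retention should give the E-alkenyl iodide that defines the 6E olefin.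

**Step 3**
Reactants: 6 but-2-yne-1,4-diol
Product: 7 4-((tert-butyldiphenylsilyl)oxy)but-2-yn-1-ol
Conditions: 6 (3 equiv), t-BuPh2SiCl (1 equiv), imidazole, DMF, 0 °C → rt
Reagents that add atoms: tert-butyl(chloro)diphenylsilane, CC(C)(C)[Si](Cl)(c1ccccc1)c1ccccc1
Why: Statistical monosilylation of a symmetrical diol used in excess should give the mono-ether, the robust TBDPS group being chosen to survive the later acidic steps (silyl ether formation).

**Step 4**
Reactants: 7 4-((tert-butyldiphenylsilyl)oxy)but-2-yn-1-ol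
Product: 9 (Z)-4-((tert-butyldiphenylsilyl)oxy)-3-iodobut-2-en-1-ol, via vinylalanate 8 (not isolated)
Conditions: NaAlH2(OCH2CH2OMe)2 (1.5 equiv), THF, 0 °C; EtOAc quench; then I2, THF, −78 → 0 °C
Reagents that add atoms: iodine, II
Why: Hydroxyl-directed trans-hydroalumination of the propargylic alcohol gives the five-membered alanate 8 with aluminium on the carbon remote from the free OH and cis to its CH2O arm, so iodinolysis with retention should give the Z-iodide that fixes the geometry of the second trisubstituted olefin, the low temperature disfavouring β-elimination of the silyloxide.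

**Step 5**
Reactants: 9 (Z)-4-((tert-butyldiphenylsilyl)oxy)-3-iodobut-2-en-1-ol
Product: 10 (Z)-[(4-bromo-2-iodobut-2-en-1-yl)oxy](tert-butyl)diphenylsilane
Conditions: CBr4 (1.2 equiv), PPh3 (1.25 equiv), CH2Cl2, 0 °C
Reagents that add atoms: carbon tetrabromide, BrC(Br)(Br)Br
Why: Appel bromination proceeds by SN2 displacement at the primary allylic carbon, so the olefin geometry and the alkenyl iodide should be untouched.

**Step 6**
Reactants: 11 2,2-dimethyl-1,3-dioxan-5-one
Product: 12 (R)-N-(2,2-dimethyl-1,3-dioxan-5-ylidene)-2-(methoxymethyl)pyrrolidin-1-amine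
Conditions: RAMP (1.0 equiv), benzene, reflux, Dean–Stark trap
Reagents that add atoms: (R)-1-amino-2-(methoxymethyl)pyrrolidine (RAMP), COC[C@H]1CCCN1N
Why: Condensation of the ketone with the N-amino auxiliary under azeotropic removal of water gives the hydrazone (hydrazone formation).

**Step 7**
Reactants: 12 RAMP hydrazone of 2,2-dimethyl-1,3-dioxan-5-one; 10 (Z)-allylic bromide
Product: 14 (R)-N-[(4R)-4-((Z)-4-((tert-butyldiphenylsilyl)oxy)-3-iodobut-2-en-1-yl)-2,2-dimethyl-1,3-dioxan-5-ylidene]-2-(methoxymethyl)pyrrolidin-1-amine, via lithium azaenolate 13 (not isolated)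
Conditions: t-BuLi (1.05 equiv), THF, −78 °C, 2 h; then 10, −100 °C → rt
Reagents that add atoms: none
Why: In this Enders RAMP-hydrazone alkylation the chelated lithium azaenolate is alkylated by SN2 attack on the allylic bromide from the face opposite to the methoxymethyl arm, which sets the single stereocentre (R) under auxiliary control, the alkenyl iodide and silyl ether being inert at −100 °C.

**Step 8**
Reactants: 14 alkylated RAMP hydrazone
Product: 15 (R)-4-[(Z)-4-((tert-butyldiphenylsilyl)oxy)-3-iodobut-2-en-1-yl]-2,2-dimethyl-1,3-dioxan-5-one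
Conditions: saturated aq. oxalic acid, Et2O, rt (two-phase)
Reagents that add atoms: water, O
Why: Two-phase oxalic acid hydrolysis cleaves the hydrazone under mild conditions that should not enolise the α-alkoxy ketone nor touch the acetonide, silyl ether or alkenyl iodide (hydrazone hydrolysis).

**Step 9**
Reactants: 15 (R)-4-substituted 2,2-dimethyl-1,3-dioxan-5-one
Product: 16 (3R,5Z)-7-((tert-butyldiphenylsilyl)oxy)-1,3-dihydroxy-6-iodohept-5-en-2-one
Conditions: AcOH/H2O (4:1), 40 °C
Reagents that add atoms: none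
Why: Aqueous acetic acid hydrolyses the 1,3-dioxane acetonide (acetal hydrolysis) while the TBDPS ether and the alkenyl iodide survive, and the acidic medium should not enolise the α-hydroxy ketone appreciably.

**Step 10**
Reactants: 16 (3R,5Z)-dihydroxy ketone
Product: 17 (3R,5Z)-1-((tert-butyldimethylsilyl)oxy)-7-((tert-butyldiphenylsilyl)oxy)-3-hydroxy-6-iodohept-5-en-2-one
Conditions: t-BuMe2SiCl (1.05 equiv), imidazole, CH2Cl2, −20 → 0 °C
Reagents that add atoms: tert-butyl(chloro)dimethylsilane, CC(C)(C)[Si](C)(C)Cl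
Why: Silylation with a bulky chlorosilane is selective for the primary over the secondary α-keto hydroxyl (chemoselective silyl ether formation), leaving the secondary OH free for lactone formation.

**Step 11**
Reactants: 17 (3R,5Z)-α-hydroxy ketone
Product: 19 (R)-4-(((tert-butyldimethylsilyl)oxy)methyl)-5-[(Z)-4-((tert-butyldiphenylsilyl)oxy)-3-iodobut-2-en-1-yl]furan-2(5H)-one, via ester ylide 18 (not isolated)
Conditions: Ph3P=C=C=O (1.3 equiv), toluene, 90 °C
Reagents that add atoms: (triphenylphosphoranylidene)ketene, O=C=C=P(c1ccccc1)(c1ccccc1)c1ccccc1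
Why: The free secondary OH adds to the cumulated ylide to give the ester-stabilised ylide 18, whose intramolecular Wittig reaction with the adjacent ketone closes the five-membered butenolide ring (Bestmann ylide butenolide synthesis) under neutral conditions that should preserve the stereocentre.

**Step 12**
Reactants: 19 (R,Z)-iodo butenolide
Product: 20 (R)-4-(((tert-butyldimethylsilyl)oxy)methyl)-5-[(E)-3-(((tert-butyldiphenylsilyl)oxy)methyl)penta-2,4-dien-1-yl]furan-2(5H)-one
Conditions: CH2=CHSnBu3 (1.3 equiv), Pd2(dba)3 (2.5 mol %), AsPh3 (20 mol %), DMF, rt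
Reagents that add atoms: tributyl(vinyl)stannane, C=C[Sn](CCCC)(CCCC)CCCC
Why: Stille coupling of the alkenyl iodide with the vinylstannane proceeds with retention of olefin geometry under neutral conditions that the butenolide tolerates, giving the 2-substituted 1,3-diene.

**Step 13**
Reactants: 20 dienyl butenolide; 5 (E)-alkenyl iodide
Product: 22 (R)-4-(((tert-butyldimethylsilyl)oxy)methyl)-5-[(2E,6E)-3-(((tert-butyldiphenylsilyl)oxy)methyl)-7-methyl-9-(2,6,6-trimethylcyclohex-1-en-1-yl)nona-2,6-dien-1-yl]furan-2(5H)-one, via alkylborane 21 (not isolated)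
Conditions: 20 (1.2 equiv), 9-BBN (1.5 equiv), THF, 0 °C → rt; then 5 (1.0 equiv), Pd(dppf)Cl2 (10 mol %), AsPh3 (10 mol %), 3 M aq. K3PO4 (3 equiv), DMF, rt
Reagents that add atoms: none
Why: 9-BBN adds anti-Markovnikov to the unhindered CH2=CH terminus of the 2-substituted buta-1,3-diene in 20 to give the primary homoallylic borane 21; zerovalent palladium then inserts into the C–I bond of 5 with retention, the base-activated borate transfers its primary alkyl group to palladium, and reductive elimination forges the C(sp2)–C(sp3) bond between the vinylic CH of the left half and the terminal CH2 of the former vinyl group. The closest known reaction type is the B-alkyl Suzuki–Miyaura coupling of 9-BBN adducts of terminal alkenes with (E)-2-methyl-1-iodoalk-1-enes, a standard late-stage fragment union for 1,5-dienes. No ring is closed and no stereocentre is created; the (R) centre and the (2E) olefin arrive intact in 20, and the (6E) geometry is transferred from 5 because oxidative addition and reductive elimination are stereoretentive. The step needs chemo- and regioselective hydroboration, which the substrate secures because the monosubstituted vinyl terminus is the only accessible electron-rich alkene (the trisubstituted diene olefin, the electron-poor butenolide C=C and the lactone C=O are inert to 9-BBN at room temperature) and boron goes to the terminal carbon. It also needs suppression of β-hydride elimination from the homoallyl–palladium intermediate, secured by the wide-bite-angle dppf ligand, and survival of the base-sensitive butenolide, for which mild aqueous K3PO4 at room temperature is chosen. In one operation the step joins the C14 and C11 halves and completes the C25 skeleton with both olefin geometries and the stereocentre in place, leaving only desilylation.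

**Step 14**
Reactants: 22 bis-silyl ether of (6E)-neomanoalide
Product: 23 (6E)-neomanoalide, (R)-4-(hydroxymethyl)-5-[(2E,6E)-3-(hydroxymethyl)-7-methyl-9-(2,6,6-trimethylcyclohex-1-en-1-yl)nona-2,6-dien-1-yl]furan-2(5H)-one
Conditions: HF·pyridine (excess), pyridine, THF, 0 °C → rt
Reagents that add atoms: none
Why: Fluoride-mediated cleavage of both silyl ethers under acidic, non-basic conditions (desilylation) should free the two primary alcohols without epimerising or opening the butenolide.

**Compound list**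
1 | dihydro-β-ionone, 4-(2,6,6-trimethylcyclohex-1-en-1-yl)butan-2-one | CC(=O)CCC1=C(C)CCCC1(C)C | starting material
2 | diethyl 4-(2,6,6-trimethylcyclohex-1-en-1-yl)but-1-en-2-yl phosphate | C=C(OP(=O)(OCC)OCC)CCC1=C(C)CCCC1(C)C | intermediate
3 | 2-(but-3-yn-1-yl)-1,3,3-trimethylcyclohex-1-ene | C#CCCC1=C(C)CCCC1(C)C | intermediate
4 | dimethyl[(1E)-2-methyl-4-(2,6,6-trimethylcyclohex-1-en-1-yl)but-1-en-1-yl]alane | C[Al](C)/C=C(\C)CCC1=C(C)CCCC1(C)C | intermediate
5 | 2-[(3E)-4-iodo-3-methylbut-3-en-1-yl]-1,3,3-trimethylcyclohex-1-ene | I/C=C(\C)CCC1=C(C)CCCC1(C)C | intermediate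
6 | but-2-yne-1,4-diol | OCC#CCO | starting material
7 | 4-((tert-butyldiphenylsilyl)oxy)but-2-yn-1-ol | OCC#CCO[Si](c1ccccc1)(c1ccccc1)C(C)(C)C | intermediate
8 | sodium 2,2-bis(2-methoxyethoxy)-3-(((tert-butyldiphenylsilyl)oxy)methyl)-2,5-dihydro-1,2-oxaaluminol-2-uide (cyclic vinylalanate) | [Na+].COCCO[Al-]1(OCCOC)OCC=C1CO[Si](c1ccccc1)(c1ccccc1)C(C)(C)C | intermediate
9 | (Z)-4-((tert-butyldiphenylsilyl)oxy)-3-iodobut-2-en-1-ol | OC/C=C(\I)CO[Si](c1ccccc1)(c1ccccc1)C(C)(C)C | intermediate
10 | (Z)-[(4-bromo-2-iodobut-2-en-1-yl)oxy](tert-butyl)diphenylsilane | BrC/C=C(\I)CO[Si](c1ccccc1)(c1ccccc1)C(C)(C)C | intermediate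
11 | 2,2-dimethyl-1,3-dioxan-5-one | CC1(C)OCC(=O)CO1 | starting material
12 | (R)-N-(2,2-dimethyl-1,3-dioxan-5-ylidene)-2-(methoxymethyl)pyrrolidin-1-amine | CC1(C)OCC(=NN2CCC[C@@H]2COC)CO1 | intermediate
13 | lithium azaenolate of 12, N-lithio-N-(2,2-dimethyl-4H-1,3-dioxin-5-yl) derivative of RAMP | CC1(C)OCC(N([Li])N2CCC[C@@H]2COC)=CO1 | intermediate
14 | (R)-N-[(4R)-4-((Z)-4-((tert-butyldiphenylsilyl)oxy)-3-iodobut-2-en-1-yl)-2,2-dimethyl-1,3-dioxan-5-ylidene]-2-(methoxymethyl)pyrrolidin-1-amine (C=N geometry open) | CC1(C)OCC(=NN2CCC[C@@H]2COC)[C@@H](C/C=C(\I)CO[Si](c2ccccc2)(c2ccccc2)C(C)(C)C)O1 | intermediate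
15 | (R)-4-[(Z)-4-((tert-butyldiphenylsilyl)oxy)-3-iodobut-2-en-1-yl]-2,2-dimethyl-1,3-dioxan-5-one | CC1(C)OCC(=O)[C@@H](C/C=C(\I)CO[Si](c2ccccc2)(c2ccccc2)C(C)(C)C)O1 | intermediate
16 | (3R,5Z)-7-((tert-butyldiphenylsilyl)oxy)-1,3-dihydroxy-6-iodohept-5-en-2-one | OCC(=O)[C@H](O)C/C=C(\I)CO[Si](c1ccccc1)(c1ccccc1)C(C)(C)C | intermediate
17 | (3R,5Z)-1-((tert-butyldimethylsilyl)oxy)-7-((tert-butyldiphenylsilyl)oxy)-3-hydroxy-6-iodohept-5-en-2-one | CC(C)(C)[Si](C)(C)OCC(=O)[C@H](O)C/C=C(\I)CO[Si](c1ccccc1)(c1ccccc1)C(C)(C)C | intermediate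
18 | (3R,5Z)-1-((tert-butyldimethylsilyl)oxy)-7-((tert-butyldiphenylsilyl)oxy)-6-iodo-2-oxohept-5-en-3-yl 2-(triphenylphosphoranylidene)acetate | CC(C)(C)[Si](C)(C)OCC(=O)[C@H](OC(=O)C=P(c1ccccc1)(c1ccccc1)c1ccccc1)C/C=C(\I)CO[Si](c1ccccc1)(c1ccccc1)C(C)(C)C | intermediate
19 | (R)-4-(((tert-butyldimethylsilyl)oxy)methyl)-5-[(Z)-4-((tert-butyldiphenylsilyl)oxy)-3-iodobut-2-en-1-yl]furan-2(5H)-one | CC(C)(C)[Si](c1ccccc1)(c1ccccc1)OC/C(I)=C/C[C@H]1OC(=O)C=C1CO[Si](C)(C)C(C)(C)C | intermediate
20 | (R)-4-(((tert-butyldimethylsilyl)oxy)methyl)-5-[(E)-3-(((tert-butyldiphenylsilyl)oxy)methyl)penta-2,4-dien-1-yl]furan-2(5H)-one | CC(C)(C)[Si](c1ccccc1)(c1ccccc1)OC/C(C=C)=C/C[C@H]1OC(=O)C=C1CO[Si](C)(C)C(C)(C)C | intermediate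
21 | B-alkyl-9-borabicyclo[3.3.1]nonane from 20 (boron on the terminal carbon of the former vinyl group) | CC(C)(C)[Si](c1ccccc1)(c1ccccc1)OC/C(CCB1C2CCCC1CCC2)=C/C[C@H]1OC(=O)C=C1CO[Si](C)(C)C(C)(C)C | intermediate
22 | (R)-4-(((tert-butyldimethylsilyl)oxy)methyl)-5-[(2E,6E)-3-(((tert-butyldiphenylsilyl)oxy)methyl)-7-methyl-9-(2,6,6-trimethylcyclohex-1-en-1-yl)nona-2,6-dien-1-yl]furan-2(5H)-one | CC1=C(CC/C(C)=C/CC/C(=C\C[C@H]2OC(=O)C=C2CO[Si](C)(C)C(C)(C)C)CO[Si](c2ccccc2)(c2ccccc2)C(C)(C)C)C(C)(C)CCC1 | intermediate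
23 | (6E)-neomanoalide, (R)-4-(hydroxymethyl)-5-[(2E,6E)-3-(hydroxymethyl)-7-methyl-9-(2,6,6-trimethylcyclohex-1-en-1-yl)nona-2,6-dien-1-yl]furan-2(5H)-one | CC1=C(CC/C(C)=C/CC/C(=C\C[C@H]2OC(=O)C=C2CO)CO)C(C)(C)CCC1 | target

**Step count and risks**
Total step count: 14. Longest linear sequence: 11 steps (steps 3, 4, 5, 7, 8, 9, 10, 11, 12, 13, 14, from but-2-yne-1,4-diol).

Steps most likely to fail:

Step 13. Under the aqueous phosphate base the butenolide may lose its γ-proton (epimerisation at C-5 through the 2-oxidofuran) or be opened by hydroxide, and a slow transmetalation would let β-hydride elimination return diene 20. The fallback is a base-free Negishi union that sets out from 20. Hydroboration with 9-BBN as before, followed by oxidation under buffered conditions (H2O2, pH 7 phosphate buffer, THF, 0 °C), should give the primary alcohol, (R)-4-(((tert-butyldimethylsilyl)oxy)methyl)-5-[(E)-3-(((tert-butyldiphenylsilyl)oxy)methyl)-5-hydroxypent-2-en-1-yl]furan-2(5H)-one F1. Iodination (I2, PPh3, imidazole, CH2Cl2, 0 °C) should give the homoallylic iodide F2. Zinc insertion (Zn dust, LiCl, THF, rt) should give the alkylzinc iodide F3, which is coupled with 5 (Pd(PPh3)4, THF, rt; homoallylzinc–alkenyl iodide Negishi coupling) and comes back to the route at 22.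

Step 11. The ring-closing Wittig reaction at the hindered α-silyloxy ketone may be slow at 90 °C, so that enolisation of the α-acyloxy ketone erodes the stereocentre or the silyl group migrates to the secondary oxygen. The fallback sets out from 17 and separates acylation from ring closure. Esterification with diethylphosphonoacetic acid (EDC·HCl, DMAP, CH2Cl2, 0 °C) should give the phosphonoacetate ester F4. An intramolecular Horner–Wadsworth–Emmons reaction under Masamune–Roush conditions (LiCl, i-Pr2NEt, MeCN, rt) then closes the butenolide and comes back to the route at 19.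

Step 9. The liberated α,α'-dihydroxy ketone may self-condense to hemiketal dimers or isomerise through the enediol, and the silyl ether may be partly lost in the acid. The fallback sets out from 15 and never frees a hydroxy ketone; the butenolide is closed by metathesis instead. Wittig methylenation (Ph3PCH3Br, KN(SiMe3)2, THF, −78 → 0 °C) should give the (R)-5-methylidene-1,3-dioxane F5. Acetonide hydrolysis (AcOH/H2O, 40 °C) should give the allylic diol F6, and primary-selective silylation (t-BuMe2SiCl, imidazole) the mono-TBS ether F7. Acylation with acryloyl chloride (i-Pr2NEt, CH2Cl2, −78 → 0 °C) should give the acrylate F8. Ring-closing metathesis with the second-generation Grubbs catalyst RuCl2(=CHPh)(PCy3)(H2IMes) in toluene at 80 °C then comes back to the route at 19.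

**Further compounds**
F1 | step 13 | (R)-4-(((tert-butyldimethylsilyl)oxy)methyl)-5-[(E)-3-(((tert-butyldiphenylsilyl)oxy)methyl)-5-hydroxypent-2-en-1-yl]furan-2(5H)-one | CC(C)(C)[Si](c1ccccc1)(c1ccccc1)OC/C(CCO)=C/C[C@H]1OC(=O)C=C1CO[Si](C)(C)C(C)(C)C
F2 | step 13 | (R)-4-(((tert-butyldimethylsilyl)oxy)methyl)-5-[(E)-3-(((tert-butyldiphenylsilyl)oxy)methyl)-5-iodopent-2-en-1-yl]furan-2(5H)-one | CC(C)(C)[Si](c1ccccc1)(c1ccccc1)OC/C(CCI)=C/C[C@H]1OC(=O)C=C1CO[Si](C)(C)C(C)(C)C
F3 | step 13 | alkylzinc iodide from F2 (C–I replaced by C–ZnI) | CC(C)(C)[Si](c1ccccc1)(c1ccccc1)OC/C(CC[Zn]I)=C/C[C@H]1OC(=O)C=C1CO[Si](C)(C)C(C)(C)C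
F4 | step 11 | (3R,5Z)-1-((tert-butyldimethylsilyl)oxy)-7-((tert-butyldiphenylsilyl)oxy)-6-iodo-2-oxohept-5-en-3-yl 2-(diethoxyphosphoryl)acetate | CC(C)(C)[Si](C)(C)OCC(=O)[C@H](OC(=O)CP(=O)(OCC)OCC)C/C=C(\I)CO[Si](c1ccccc1)(c1ccccc1)C(C)(C)C
F5 | step 9 | (R)-4-[(Z)-4-((tert-butyldiphenylsilyl)oxy)-3-iodobut-2-en-1-yl]-2,2-dimethyl-5-methylidene-1,3-dioxane | CC1(C)OCC(=C)[C@@H](C/C=C(\I)CO[Si](c2ccccc2)(c2ccccc2)C(C)(C)C)O1
F6 | step 9 | (3R,5Z)-7-((tert-butyldiphenylsilyl)oxy)-6-iodo-2-methylidenehept-5-ene-1,3-diol | OCC(=C)[C@H](O)C/C=C(\I)CO[Si](c1ccccc1)(c1ccccc1)C(C)(C)C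
F7 | step 9 | (3R,5Z)-1-((tert-butyldimethylsilyl)oxy)-7-((tert-butyldiphenylsilyl)oxy)-6-iodo-2-methylidenehept-5-en-3-ol | CC(C)(C)[Si](C)(C)OCC(=C)[C@H](O)C/C=C(\I)CO[Si](c1ccccc1)(c1ccccc1)C(C)(C)C
F8 | step 9 | (3R,5Z)-1-((tert-butyldimethylsilyl)oxy)-7-((tert-butyldiphenylsilyl)oxy)-6-iodo-2-methylidenehept-5-en-3-yl prop-2-enoate | CC(C)(C)[Si](C)(C)OCC(=C)[C@H](OC(=O)C=C)C/C=C(\I)CO[Si](c1ccccc1)(c1ccccc1)C(C)(C)C
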